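The data were generated by integration for substances that don't exist, noise included.

I decide to carry one number through these flasks, the selectivity factor: how much faster target is used up than electrophile at equal amounts.

in all of them: electrophile 20 mM

| charge | nucleophile | free base | scavenger | remark | time |
|---|---|---|---|---|---|
| eta | 40 mM | 4.6 mM | 6 mM | run made earlier |  |
| gamma | 40 mM | 15 mM | 6 mM | run made earlier |  |
| ochre | 40.0 mM | 6.00 mM | 6.00 mM |  | 10 h |
| blue | 40.0 mM | 12.0 mM | 6.00 mM |  | 10 h |
| amber | 40.0 mM | 24.0 mM | 6.00 mM |  | 10 h |

| run | time / h | electrophile / % | target / % |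
|---|---|---|---|
| eta | 1.00 | 52.3 | 29.9 |
| eta | 2.00 | 36.7 | 30.8 |
| eta | 3.00 | 29.3 | 28.7 |
| eta | 4.00 | 25.3 | 27.0 |
| eta | 5.00 | 23.2 | 25.0 |
| gamma | 0.417 | 72.4 | 21.6 |
| gamma | 1.33 | 43.0 | 31.0 |
| gamma | 2.50 | 27.2 | 28.1 |
| gamma | 4.00 | 17.6 | 22.8 |
| gamma | 5.00 | 15.0 | 20.4 |

(each reading ± 0.3 percentage points)



- part of the electrophile that has reacted at the end, ochre
- part of the electrophile that has reacted at the end, blue
- part of the electrophile that has reacted at the end, amber
- what raising the concentration of free base from its lowest to its highest value here does to the part of the electrophile that has reacted (changes below 5 percentage points count as none) (it rises / no change / it falls)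

If both steps lean on the same partner, that partner cancels, and the rate of making target over the rate of using it is electrophile over factor times target. The runs allow this. Eta, with 4.6 mM of free base, holds 28.7% target at 29.3% electrophile, and gamma, with 15 mM, holds 28.1% at 27.2%. Free base seems to move the clock, not the split.

Between the second and third eta readings, 7.4 percentage points of electrophile is lost, while target falls by 2.1 points. Target used is the sum of these, and scaling by mean electrophile over mean target gives a factor, as a reading, of 1.42. Integrated, target is (a − a^s)/(s − 1), with a the fraction of electrophile left and s the factor.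

The factor tells nothing of the clock, so for the amounts reacted I lean on the forecast, which gives 84.5%, 90% and 93% and says it rises; its ground is that the “second step does depend on base”. At its ochre value, my curve puts target near 20.0%.

The flasks give 85.1%, 89.6% and 93.1% reacted: it rises, by 8 points.

    electrophile + nucleophile → acid set free + target (k = 21.0 L mol⁻¹ h⁻¹)
    nucleophile + acid set free ⇌ protonated nucleophile, settled at all times (K = 7300 L mol⁻¹)
    acid set free + free base ⇌ salt of the base, settled at all times (K = 2.80 × 10⁶ L mol⁻¹)
    acid set free + free base ⇌ idle adduct, settled at all times (K = 73.0 L mol⁻¹)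
    acid set free + scavenger → scavenged by-product (k = 350 L mol⁻¹ h⁻¹)
    crystals ⇌ acid set free, rate k6*(cs6 - [acid set free]) while solid is left; crystals form when [acid set free] > cs6 (solubility = 14.0 mM, k = 3.60 h⁻¹)
    nucleophile + target → over-reaction product (k = 29.0 L mol⁻¹ h⁻¹)

In ochre, target is made 1.45 times as fast as it is used up at 0.797 h, but at 10.0 h that ratio has drifted to 0.535, and the factor with the end state of 14.9% electrophile and 20.2% target gives 0.519, with over-reaction product at 64.9%. A neighbour of ochre, charged with 34 mM of electrophile, ends with 38.0% electrophile, where the curve gives 30.2% target and the flask holds 30.7%.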